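The readings are simulated for an exercise; noise was put on by code.

Read the gains first.

| setting | ochre | flask |
|---|---|---|
| starting material | 1 mM (in portions, 3) | 1.0 mM (in portions, 3) |
| partner | 0.80 mM | 0.800 mM |
| initiator | 10 µM | 10 µM |
| remark | the very flask that is asked about, followed so far; portions every 15 s | the portions of starting material follow each other after 15 s, the first at the start |
| time |  | 20 min |

ochre run (percent of the starting material charged)

| time / min | starting material / % | target / % |
|---|---|---|
| 0.500 | 44.9 | 21.5 |
| 1.00 | 60.1 | 39.4 |
| 1.50 | 59.7 | 40.1 |
| 2.50 | 59.5 | 40.3 |
| 3.00 | 59.1 | 41.0 |
| 4.00 | 59.3 | 41.4 |

(each reading ± 0.3 percentage points)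

- the reaction counts as stopped when no species that holds the starting material changes by six tenths of a point or more over the second half of the time

1. which holds at 20 min: what has brought the reaction to rest, or that it has not come to rest (it is still moving / forward and back rates have come level / the partner has run out first / all of the starting material has reacted)
2. part of the starting material gone at 20 min
3. the target standing at 20 min, as a percentage of the starting material charged

This reckoning is separate from the forecast.

1. In the ochre run, target gains 18 percentage points from 0.500 min to 1.00 min, then 0.7 points over the next equal step, a ratio of 25.6.

2. That ratio is 1.41 decades, so on these readings the rate of making target falls by one decade every τ = 0.355 min.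

3. Across that fall in the ochre run, starting material reads 60.1 %, then 59.7 %, so it is not what is being lost. The reckoning takes partner as the lost species, at first order.

4. From 1.50 min to 20 min lie 52.1 such decades, so the reckoning has partner run out first.

5. The weak link is the late climb: in the ochre run, target rises 1.3 points after 1.50 min. Target made from starting material should show as an equal fall, yet starting material falls 0.4 points, and a difference of two readings scatters by 0.42 points. The plateau is therefore taken as flat.

6. The plateau means give target 40.7 % and conversion 40.6 %. With cA the starting material and cB the partner charged, f = 0.509. This partner yield, target at rest per partner charged, is about half.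

The forecast differs: it is still moving, conversion 46 %, target 46 %. Its ground: “the 10–20 min change exceeds 0.6 points, so it is still moving”.

The flask gives: the partner has run out first, conversion 41.4 %, target 40.5 %.

    initiator → 2 initiating radical (k = 5.37 × 10⁻⁴ s⁻¹)
    starting material + initiating radical → capped initiator + first chain carrier (k = 3.39 × 10⁸ M⁻¹ s⁻¹)
    partner + first chain carrier → target + second chain carrier (k = 8.93 × 10⁶ M⁻¹ s⁻¹)
    starting material + second chain carrier → by-product + first chain carrier (k = 4.83 × 10⁶ M⁻¹ s⁻¹)
    2 first chain carrier → ended chains A (k = 3.00 × 10⁷ M⁻¹ s⁻¹)
    2 second chain carrier → ended chains B (k = 3.70 × 10⁸ M⁻¹ s⁻¹)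
    partner → decomposed reagent (k = 0.0225 s⁻¹)

In the flask, partner fed two steps together: by 2.00 min the making of target had >99.9 % of its turnover to the asked time behind it, and by 4.00 min the loss to decomposed reagent had 100 %. With partner, the limiting reagent, at 0 % at 20.0 min, target stands at 40.5 %, where f × cB/cA gives 40.7 %, and decomposed reagent holds 0.395 mM; the neighbour flask with 0.025 mM of initiator, its other charges as in the flask, reaches a partner yield of 0.573, more than f, with target at 45.8 % and decomposed reagent at 0.342 mM.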